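## Structural features

1. The target is the (2E)-dodec-2-enamide of an amino alcohol built on a bicyclo[3.3.1]nonan-9-one. The numbering of the 3-oxatricyclo[4.3.1.0^2,4]decan-10-one name is used for every compound below: C1 bridgehead carbinol, C2 and C4 epoxide carbons, O3, C5 methoxy carbon, C6 bridgehead CH, C7 carbinol, C8 amide-bearing carbon, C9 methylene, C10 ketone.
2. Ring A (C1, C9, C8, C7, C6, C10) and ring B (C1, C2, C4, C5, C6, C10) share the bridge C1–C10(=O)–C6. Ring B carries the C2–C4 epoxide and the C5 methoxy group, ring A the cis amino alcohol.
3. The seven stereocentres C1, C2, C4, C5, C6, C7 and C8 are contiguous. On ring B the C1 hydroxyl, the epoxide oxygen and the C5 methoxy group all lie on the exo face, away from ring A. On ring A the C8 amide is equatorial and the C7 hydroxyl axial, cis to the amide and gauche to the C10 carbonyl.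
4. Fragile groups: the β-hydroxy ketone C7/C10 (retro-aldol), the β-methoxy ketone C5/C10 (elimination is held back only because C6 is a bridgehead), the epoxide next to the tertiary α-ketol, and the conjugated enamide.
5. The real difficulty is the bridged carbocycle with a bridgehead tertiary alcohol beside the bridging ketone, in which five of the six ring B carbons are oxygenated.
6. Feature exploited: ring B, with oxygen on C10 and the C9 carbon on C1, is the skeleton of an ortho-substituted phenol, and C9–C8(N)–C7(O) is an alanine chain. The nine core carbons are therefore those of L-ortho-tyrosine, with C8 already correct. The two bonds the amino acid lacks, C6–C7 and C5–OMe, sit α and β to the C10 ketone and can form in one conjugate addition/aldol event.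
7. In one sentence: a methoxide-triggered oxa-Michael/aldol cascade folds a dearomatised and epoxidised L-ortho-tyrosinal amide (an ortho-quinol epoxide carrying its own aldehyde) into the complete bicycle.

## Logic of the disconnections

**10 to 9 to 8 (stored as 7).** The bonds cut are C6–C7 (retro-aldol) and C5–OMe (retro-oxa-Michael). Both depend on the same enolate across C10/C6, so they are cut together. This opens ring A and removes C5, C6 and C7 at once, going from a bridged tricycle with seven stereocentres to the monocyclic epoxy enone 8 with four (C1, C2, C4, C8). 8 is handled as its ring tautomer 7. Demand on the forward step: methoxide must add to C5 on the face of the epoxide, 9 must be trapped by the aldehyde on the C9 face before the epoxy enone is damaged, and C7 must form with its oxygen gauche to C10.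

**7 to 6.** The C1–O–C7 lactol bond is cut and C7 goes back to the alcohol oxidation level. The aldehyde is the only configurationally labile group; as the alcohol in 6 it is inert during the oxidation of ring B, and the C1 hydroxyl stays free. The gain is a stable, separable intermediate. Demand: oxidation of a primary alcohol beside a tertiary one that stops at the lactol.

**6 to 5 to 4.** The bonds cut are C2–O and C4–O of the epoxide, then C1–O; 5 then rearomatises to 4. Oxygen on C1 and C10 with a C2=C4–C5=C6 diene is the pattern of a hydroxylated phenol. The gain is the loss of all three remaining ring B stereocentres: ring B becomes a benzene ring. Demand: oxygen must go to the alkyl-bearing ortho carbon C1 and not to C6–H, on the face that gives (1S) relative to C8. The distal olefin C2=C4 must then be epoxidised syn to the new hydroxyl faster than 5 dimerises.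

**4 to 2 and 3.** The amide C–N bond is cut. The acyl chain is inert to everything that follows, so it is put on first and no nitrogen protecting group is needed. Demand: N-acylation in preference to O-acylation, with no migration of the double bond.

**2 to 1.** C7 returns to the carboxyl level. This reaches a commercial amino acid with C8 in place. Demand: reduction without racemisation.

## Other disconnections considered

Alternative 1: This is the first disconnection that comes to mind. Only C6–C7 is cut, as an intramolecular aldol of a fully functionalised, saturated ring B: the β-methoxy epoxy ketone aldehyde A1, assembled stepwise from a non-aromatic cyclohexenone. The forward key step is enolisation of A1 at C6 and aldol closure. The enolate of A1 is the very species that expels methoxide by E1cB, so a C5 stereocentre set beforehand would be at risk in the step that needs the enolate. A1 also already holds five of the seven stereocentres, which would have to be installed one by one on a flexible monocycle. The chosen plan reaches the same enolate from a flat arene and lets the ring closure choose C5.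

Alternative 2: C1–C9 and C6–C7 are cut together, as a [3+3] Michael/aldol annulation of the 2-amidoacrolein A2 (C9–C8–C7) with the ring B α-ketol A3. In the forward step C1 of the enediolate of A3 would add to A2, and C6 would then close on the aldehyde. The union is convergent, but the first bond needs C-alkylation at the oxygen-bearing, fully substituted C1 in preference to the freer C6 and to O-alkylation. C8 would arise from an unguided protonation, and A3 is itself a β-methoxy ketone prone to elimination. In the chosen plan C1–C9 and C8 come from the amino acid.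

Alternative 3: C8–N and C7–O are cut, as a late cis-aminohydroxylation (K2OsO2(OH)4 with a chloramine salt) of the bicyclic olefin A4 from its exo face. The suprafacial exo addition should give the right relative configuration at C7 and C8. The regiochemistry (nitrogen at C8 and not at C7) has no handle in A4: the C1 hydroxyl is equatorial and cannot tether nitrogen to the equatorial position at C8. A4 would also need its own enantioselective synthesis, so the nitrogen and a stereocentre that the chosen plan takes from the chiral pool would cost extra steps and a selectivity problem.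

Key step: step 5

Assumption: the biaryl iodide is taken as whichever antipode is matched with the (8S) side chain for oxygen delivery to give (1S). The C1 epimers are diastereomers and separable at the stage of 6.

## Steps

Step 1
Reactants: 1 L-ortho-tyrosine, (2S)-2-amino-3-(2-hydroxyphenyl)propanoic acid
Product: 2 L-ortho-tyrosinol, (2S)-2-amino-3-(2-hydroxyphenyl)propan-1-ol
Conditions: NaBH4 (2.5 equiv), I2 (1.1 equiv), THF, 0 °C to reflux; MeOH; aq KOH
Reagents that add atoms: none
Why: NaBH4/I2 generates borane in the flask, which reduces the carboxyl group of the amino acid to the primary alcohol (amino acid to amino alcohol reduction) and leaves the phenol ring untouched; C8 is not enolisable under these conditions and is carried over from the chiral pool.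

Step 2
Reactants: 2 L-ortho-tyrosinol; 3 (2E)-dodec-2-enoic acid
Product: 4 (2E)-N-[(2S)-1-hydroxy-3-(2-hydroxyphenyl)propan-2-yl]dodec-2-enamide
Conditions: DCC (1.05 equiv), HOBt (1.0 equiv), DMF–CH2Cl2, 0 °C to rt
Reagents that add atoms: none
Why: Carbodiimide/HOBt amide coupling; the primary amine out-competes the phenol and the primary alcohol for the active ester, and the conjugated (E) double bond of the acid does not isomerise under these neutral conditions.

Step 3
Reactants: 4 (2E)-N-[(2S)-1-hydroxy-3-(2-hydroxyphenyl)propan-2-yl]dodec-2-enamide
Product: 6 (2E)-N-[(2S)-1-hydroxy-3-[(1S,2S,6S)-2-hydroxy-3-oxo-7-oxabicyclo[4.1.0]hept-4-en-2-yl]propan-2-yl]dodec-2-enamide, via ortho-quinol diol 5 (not isolated)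
Conditions: 2,2'-diiodo-1,1'-binaphthalene (20 mol %) of the handedness that delivers the (1S) ortho-quinol, mCPBA (1.2 equiv), CH2Cl2 (0.01 M), −20 to 0 °C; then dimethyldioxirane (1.5 equiv, acetone), −20 °C; Me2S
Reagents that add atoms: mCPBA, OOC(=O)c1cccc(Cl)c1; dimethyldioxirane, CC1(C)OO1
Why: Hydroxylative phenol dearomatisation: the pentavalent iodine (iodyl) species formed from the aryl iodide and mCPBA binds the phenol oxygen and transfers oxygen to the ortho carbon C1 through a [2,3]-type shift (C1 is the alkyl-bearing, more electron-rich ortho carbon), and the C2-symmetric biaryl, matched with C8, should select the face that gives (1S). Dimethyldioxirane then epoxidises the electron-richer distal olefin C2=C4 of dienone 5 in cold dilute solution before it can dimerise, on the face of the C1 hydroxyl (hydrogen-bond direction, reinforced by the bulk of the C9 chain on the other face), which sets C2 and C4; the enone C5=C6 and the enamide are too electron-poor to react.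

Step 4
Reactants: 6 (2E)-N-[(2S)-1-hydroxy-3-[(1S,2S,6S)-2-hydroxy-3-oxo-7-oxabicyclo[4.1.0]hept-4-en-2-yl]propan-2-yl]dodec-2-enamide
Product: 7 (2E)-N-[(1S,2S,4'S,6S)-5'-hydroxy-3-oxospiro[7-oxabicyclo[4.1.0]hept-4-ene-2,2'-oxolan]-4'-yl]dodec-2-enamide (spiro-lactol, both C5' anomers)
Conditions: IBX (1.3 equiv), DMSO, rt
Reagents that add atoms: none
Why: IBX oxidation of a 1,4-diol: the primary alcohol gives the aldehyde, which is captured at once by the C1 hydroxyl as the five-membered lactol, the stage at which IBX in DMSO is known to stop; ring closure also shields C8 from enolisation.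

Step 5
Reactants: 7 (2E)-N-[(1S,2S,4'S,6S)-5'-hydroxy-3-oxospiro[7-oxabicyclo[4.1.0]hept-4-ene-2,2'-oxolan]-4'-yl]dodec-2-enamide
Product: 10 (2E)-N-[(1S,2S,4S,5S,6S,7R,8S)-1,7-dihydroxy-5-methoxy-10-oxo-3-oxatricyclo[4.3.1.0^2,4]decan-8-yl]dodec-2-enamide, via open hydroxy aldehyde 8 (not isolated), via methoxy enolate 9 (not isolated)
Conditions: Mg(OMe)2 (1.2 equiv), MeOH–THF 1:1 (0.02 M), −20 to 0 °C; aq NH4Cl
Reagents that add atoms: methanol, CO (delivered as magnesium methoxide, C[O-].C[O-].[Mg+2])
Why: Mg(OMe)2 opens lactol 7 to the magnesium alkoxide of 8, in which the metal is chelated between the C1 oxygen and the C10 carbonyl and so activates the enone; methoxide then adds reversibly to C5, the only Michael terminus left once C2=C4 has been epoxidised, to give enolate 9. The enolate carbon C6 attacks the aldehyde C7 in a 6-(enolendo)-exo-trig aldol that closes ring A (C1–C9–C8–C7–C6–C10) and with it the bicyclo[3.3.1]nonanone; the closest known reaction type is the base-mediated oxa-Michael/intramolecular aldol cascade of quinol-type cyclohexadienones that carry a tethered aldehyde, transposed here to an ortho-quinol epoxide. C6 is fixed by C1, because the new bond can only form on the face of ring B that carries C9. C5 is decided at the aldol step (Curtin–Hammett, the oxa-Michael step being reversible): the enolate with methoxy axial on the face opposite to the tether, the face of the epoxide and the C1 oxygen, closes through the stereoelectronically preferred trans-diaxial arrangement, whereas its C5 epimer would have to hold the methoxy group endo against C7. C7 is set by a chair for ring A with the C8 amide equatorial and the metal bridging the enolate and aldehyde oxygens (closed, Zimmerman–Traxler-like), which places the C7 oxygen gauche to C10, that is axial and cis to the amide. The step needs conjugate addition to win over methanolysis or base-induced opening of the epoxy enone; the low temperature, a weakly basic chelating methoxide source and the cis relation of the C1 oxygen to the epoxide (no Payne rearrangement possible) serve this. Epimerisation of the aldehyde at C8 would be self-correcting, since only the (8S) epimer can close with an equatorial amide. Once formed, 10 cannot lose methanol by E1cB because C6 is a bridgehead.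

## Compound list

1 | L-ortho-tyrosine, (2S)-2-amino-3-(2-hydroxyphenyl)propanoic acid | N[C@@H](Cc1ccccc1O)C(=O)O | starting material
2 | L-ortho-tyrosinol, (2S)-2-amino-3-(2-hydroxyphenyl)propan-1-ol | N[C@@H](Cc1ccccc1O)CO | intermediate
3 | (2E)-dodec-2-enoic acid | CCCCCCCCC/C=C/C(=O)O | starting material
4 | (2E)-N-[(2S)-1-hydroxy-3-(2-hydroxyphenyl)propan-2-yl]dodec-2-enamide | CCCCCCCCC/C=C/C(=O)N[C@@H](Cc1ccccc1O)CO | intermediate
5 | (2E)-N-[(2S)-1-hydroxy-3-[(1S)-1-hydroxy-6-oxocyclohexa-2,4-dien-1-yl]propan-2-yl]dodec-2-enamide (ortho-quinol diol) | CCCCCCCCC/C=C/C(=O)N[C@H](CO)C[C@@]1(O)C(=O)C=CC=C1 | intermediate (not isolated)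
6 | (2E)-N-[(2S)-1-hydroxy-3-[(1S,2S,6S)-2-hydroxy-3-oxo-7-oxabicyclo[4.1.0]hept-4-en-2-yl]propan-2-yl]dodec-2-enamide (epoxide cis to the tertiary hydroxyl) | CCCCCCCCC/C=C/C(=O)N[C@H](CO)C[C@@]1(O)C(=O)C=C[C@@H]2O[C@@H]21 | intermediate
7 | (2E)-N-[(1S,2S,4'S,6S)-5'-hydroxy-3-oxospiro[7-oxabicyclo[4.1.0]hept-4-ene-2,2'-oxolan]-4'-yl]dodec-2-enamide (spiro-lactol, both anomers) | CCCCCCCCC/C=C/C(=O)N[C@H]1C[C@@]2(OC1O)C(=O)C=C[C@@H]3O[C@@H]32 | intermediate
8 | (2E)-N-[(2S)-1-[(1S,2S,6S)-2-hydroxy-3-oxo-7-oxabicyclo[4.1.0]hept-4-en-2-yl]-3-oxopropan-2-yl]dodec-2-enamide (open hydroxy aldehyde) | CCCCCCCCC/C=C/C(=O)N[C@H](C=O)C[C@@]1(O)C(=O)C=C[C@@H]2O[C@@H]21 | intermediate (not isolated)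
9 | (1S,2S,5S,6S)-2-[(2S)-2-[(2E)-dodec-2-enamido]-3-oxopropyl]-2-hydroxy-5-methoxy-7-oxabicyclo[4.1.0]hept-3-en-3-olate (methoxy enolate, as its magnesium salt; methoxy cis to the epoxide) | CCCCCCCCC/C=C/C(=O)N[C@H](C=O)C[C@@]1(O)C([O-])=C[C@H](OC)[C@@H]2O[C@@H]21 | intermediate (not isolated)
10 | (2E)-N-[(1S,2S,4S,5S,6S,7R,8S)-1,7-dihydroxy-5-methoxy-10-oxo-3-oxatricyclo[4.3.1.0^2,4]decan-8-yl]dodec-2-enamide | CCCCCCCCC/C=C/C(=O)N[C@H]1C[C@@]2(O)C(=O)[C@@H]([C@H]1O)[C@H](OC)[C@@H]1O[C@@H]12 | target

## Step count and least certain steps

Total step count: 5. Longest linear sequence: 5 steps (1 to 2 to 4 to 6 to 7 to 10); 3 enters in step 2.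

**Step 5 (key step).** Most likely to go wrong: poor facial selectivity of the methoxide addition at C5, since attack anti to an allylic epoxide oxygen is the usual kinetic preference, so the outcome rests on the aldol step selecting the right enolate. Base-induced opening of the epoxy enone (deprotonation at C4) before conjugate addition is the second danger.

Fallback: the order of events is changed so that the cascade runs on the dienone and the epoxide is put on last, on the rigid bicycle. It sets out from 4 and comes back at 10. 4 is hydroxylated as in step 3 but without dimethyldioxirane, and the cold dilute solution of 5 is treated with IBX in DMSO to give the dienone spiro-lactol (2E)-N-[(3S,5S)-2-hydroxy-6-oxo-1-oxaspiro[4.5]deca-7,9-dien-3-yl]dodec-2-enamide F1. Mg(OMe)2 in methanol then gives the bicyclic olefin (2E)-N-[(1S,3S,4R,5S,6R)-1,4-dihydroxy-6-methoxy-9-oxobicyclo[3.3.1]non-7-en-3-yl]dodec-2-enamide F2, in which the choice of face at C5 is no longer coupled to an epoxide. Epoxidation of F2 with dimethyldioxirane, or with VO(acac)2/t-BuOOH directed by the C1 hydroxyl, can only take place on the exo face of the bicyclononene and gives 10. The price is possible competition from 1,6-addition of methoxide at C2.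

**Step 3.** Most likely to go wrong: oxygen transfer to C6–H in place of C1 (which leads towards a catechol), weak facial control at C1 by the chiral iodine species, and [4+2] dimerisation of 5 before it is epoxidised.

Fallback: C1–O is formed intramolecularly by carboxylate capture under catalyst control. It sets out from 1 and 3 and comes back at 5, which is epoxidised to 6 as in step 3.
- 3 is converted into (2E)-dodec-2-enoyl chloride F3, which acylates 1 under Schotten–Baumann conditions to give (2S)-2-[(2E)-dodec-2-enamido]-3-(2-hydroxyphenyl)propanoic acid F4.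
- A catalytic enantioselective oxidative ortho-spirolactonisation (C2-symmetric chiral aryl iodide, mCPBA) closes the spirolactone (2E)-N-[(3S,5S)-2,6-dioxo-1-oxaspiro[4.5]deca-7,9-dien-3-yl]dodec-2-enamide F5. Here oxygen can only reach C1.
- F5 is reduced without concentration with LiBH4 to the triol (2E)-N-[(2S)-1-[(1S)-1,6-dihydroxycyclohexa-2,4-dien-1-yl]-3-hydroxypropan-2-yl]dodec-2-enamide F6 (lactone to diol, ketone to dienol).
- MnO2 reoxidises only the dienylic secondary alcohol of F6 and returns 5.

**Step 4.** Most likely to go wrong: over-oxidation of the lactol to the spiro-lactone, or slow loss of the epoxy enone during a sluggish oxidation.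

Fallback: the oxidation is moved in front of the dearomatisation, where nothing else is sensitive. It sets out from 4 and comes back at 7. 4 is oxidised (SO3·pyridine, DMSO, i-Pr2NEt) to the aldehyde, which is stored as its cyclic hemiacetal with the phenol, the chromanol (2E)-N-[(3S)-2-hydroxy-3,4-dihydro-2H-chromen-3-yl]dodec-2-enamide F7. Under the conditions of step 3 the open form of F7 is hydroxylated at C1, the aldehyde is re-trapped by the new C1 hydroxyl (the dienone spiro-lactol F1 of the step 5 fallback), and epoxidation in the same flask gives 7. The price is that the epoxidation then relies on the steric bias of the spiro ring and not on a free hydroxyl.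

## Further compounds

F1 | step 5 | (2E)-N-[(3S,5S)-2-hydroxy-6-oxo-1-oxaspiro[4.5]deca-7,9-dien-3-yl]dodec-2-enamide | CCCCCCCCC/C=C/C(=O)N[C@H]1C[C@@]2(OC1O)C(=O)C=CC=C2
F2 | step 5 | (2E)-N-[(1S,3S,4R,5S,6R)-1,4-dihydroxy-6-methoxy-9-oxobicyclo[3.3.1]non-7-en-3-yl]dodec-2-enamide | CCCCCCCCC/C=C/C(=O)N[C@H]1C[C@@]2(O)C(=O)[C@@H]([C@H]1O)[C@H](OC)C=C2
F3 | step 3 | (2E)-dodec-2-enoyl chloride | CCCCCCCCC/C=C/C(=O)Cl
F4 | step 3 | (2S)-2-[(2E)-dodec-2-enamido]-3-(2-hydroxyphenyl)propanoic acid | CCCCCCCCC/C=C/C(=O)N[C@@H](Cc1ccccc1O)C(=O)O
F5 | step 3 | (2E)-N-[(3S,5S)-2,6-dioxo-1-oxaspiro[4.5]deca-7,9-dien-3-yl]dodec-2-enamide | CCCCCCCCC/C=C/C(=O)N[C@H]1C[C@@]2(OC1=O)C(=O)C=CC=C2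
F6 | step 3 | (2E)-N-[(2S)-1-[(1S)-1,6-dihydroxycyclohexa-2,4-dien-1-yl]-3-hydroxypropan-2-yl]dodec-2-enamide (both carbinol epimers at C10) | CCCCCCCCC/C=C/C(=O)N[C@H](CO)C[C@@]1(O)C(O)C=CC=C1
F7 | step 4 | (2E)-N-[(3S)-2-hydroxy-3,4-dihydro-2H-chromen-3-yl]dodec-2-enamide | CCCCCCCCC/C=C/C(=O)N[C@H]1Cc2ccccc2OC1O
A1 | alternative 1 | (2E)-N-[(2S)-1-[(1S,2S,5S,6S)-2-hydroxy-5-methoxy-3-oxo-7-oxabicyclo[4.1.0]heptan-2-yl]-3-oxopropan-2-yl]dodec-2-enamide | CCCCCCCCC/C=C/C(=O)N[C@H](C=O)C[C@@]1(O)C(=O)C[C@H](OC)[C@@H]2O[C@@H]21
A2 | alternative 2 | (2E)-N-(3-oxoprop-1-en-2-yl)dodec-2-enamide | CCCCCCCCC/C=C/C(=O)NC(=C)C=O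
A3 | alternative 2 | 2-hydroxy-5-methoxy-7-oxabicyclo[4.1.0]heptan-3-one (methoxy cis to the epoxide, carbinol centre open) | O=C1C[C@H](OC)[C@@H]2O[C@@H]2C1O
A4 | alternative 3 | (1S,2S,4S,5S,6S)-1-hydroxy-5-methoxy-3-oxatricyclo[4.3.1.0^2,4]dec-7-en-10-one | C(C[C@@]1(O)C(=O)[C@@H]2[C@H](OC)[C@@H]3O[C@@H]31)=C2
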